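(The runs are simulated from invented constants, noise included.)

32 h lies far beyond the last reading at 13 h, and your hunch is that L keeps climbing through that gap in the west run. I doubt it, and one division shows why.

| flask | E | J | L | time |
|---|---|---|---|---|
| south-east | 0.600 M | 0.660 M |  |  |
| south-west | 0.360 M | 0.420 M |  |  |
| north-west | 0.600 M | 2.00 M |  |  |
| south | 0.600 M | 0.660 M | 0.180 M |  |
| west | 0.600 M | 0.660 M |  | 32 h |

- south-east run (time / h: [L] / M): 0.52: 0.032; 0.89: 0.044; 1.5: 0.088; 2.6: 0.136; 4.4: 0.205; 7.6: 0.262; 13: 0.273
- south-west run (time / h: [L] / M): 0.52: 0.011; 0.89: 0.013; 1.5: 0.032; 2.6: 0.052; 4.4: 0.073; 7.6: 0.112; 13: 0.135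
- north-west run (time / h: [L] / M): 0.52: 0.097; 0.89: 0.155; 1.5: 0.234; 2.6: 0.286; 4.4: 0.235; 7.6: 0.142; 13: 0.060
- south run (time / h: [L] / M): 0.52: 0.231; 0.89: 0.278; 1.5: 0.330; 2.6: 0.373; 4.4: 0.426; 7.6: 0.450; 13: 0.451

(readings scatter by 0.005 M)

* apparent order in [E] of the starting rate, round the charge of the south-east run (the rate where two percent of its E have turned into L) (one fixed amount of L, the same in the runs compared)
* apparent order in [J] of the starting rate, round the charge of the south-east run (the rate where two percent of its E have turned into L)
* L in the west run at 32 h, as a share of the E charged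

- Overall: E + J -> L.
- Constant volume, constant temperature.
- "The second partner" is J.
- An order is taken over about fifteen percent of the charge, up and down.

In the north-west run, where J is charged above E, cL falls from 0.142 M at 7.6 h to 0.060 M at 13 h. Read as a pseudo-first-order decay, that is 0.160 h⁻¹. I take J to be what consumes L there, so an L lost has cost a second J.

The south-east run has the west run's charge, with J above E by 0.0600 M. Between 7.6 h and 13 h its cL gains 0.0110 M, about twice the scatter, so I read its last reading as a flat end. I carry one number from it, Y = 0.414, the L standing at the flat end per J charged. The south run, which started with L, has gained 0.411 per J charged at its last reading, the same within the scatter.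

Y times the J charged, over the E charged, gives me 45.5% for the west run. The forecast says 46% (41% to 50%), on the ground that “The reaction therefore stalls”. For the orders it gives 1 in E (0.75 to 1.3) and 1 in J (0.8 to 1.25).

The flask gives 1.1 in E, 1.0 in J and 47.3%, each inside the forecast's range.

    E + J → L (0.1368 M⁻¹ h⁻¹)
    E + J → Z (0.07452 M⁻¹ h⁻¹)
    L + J → Z (0.1591 M⁻¹ h⁻¹)
    E + J + L → 2 L (1.238 M⁻² h⁻¹)

At 32 h the west run stands at Y = 0.430, and the main reason it stays so low is the loss of L with J to Z. In the same run with that step taken away, L reaches 80.0% of the E charged instead of 47.3%, a difference of 33 percentage points. Counted per J charged at the same time, that run has Y = 0.727.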